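**Plan**

- Retrosynthesis, using spiro numbering O1, C2 (methyl and chain), C3, C4, spiro C5, ketone C6, alkene C7=C8, carbinol C9: the C9 acetyl is cut back to an isopropenyl group (ozonolysis). The C7=C8 bond is then cut by ring-closing metathesis. The two C5 arms (C6 acyl, C9 carbinol) go back to CH2OSi and CO2Me, the O1–C5 bond to an epoxide opening, and the C4–C5 bond to a B-alkyl Suzuki coupling.
- Enabling feature: C7=C8 of the cyclopentenone carries two methyl groups and C9 carries OH plus a latent isopropenyl. C9 can therefore stay a non-stereogenic bis(isopropenyl) carbinol until the ring closure selects one of the two groups.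
- Forward order: phytol is converted into (R)-isophytol and joined to a four-carbon alkenyl iodide. The oxolane (ring A) closes by epoxide opening, the two arms on C5 are built up, the cyclopentenone (ring B) closes by metathesis, and ozonolysis comes last.
- Stereochemistry: the chain centres come from natural phytol. C2 comes from a Sharpless epoxidation of phytol and C5 from a second Sharpless epoxidation followed by opening with inversion. C9 comes from diastereotopic group selection in the metathesis, controlled by C5.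

Key step: step 14

Assumption: commercial natural phytol is taken as the pure (2E,7R,11R) isomer, and the secondary carbinol centre made in step 12 is carried as an epimer mixture because step 13 removes it.

Remark: the quaternary oxolane carbon keeps one spatial arrangement from 11 to 23. Its descriptor (S or R) changes only because the CIP ranking of its two carbon arms changes; the same holds for the oxirane CH carbon in 3 and the carbinol carbon in 8.

**Route**

Step 1
Reactants: 1 natural (2E,7R,11R)-phytol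
Product: 2 [(2R,3R)-3-methyl-3-[(4R,8R)-4,8,12-trimethyltridecyl]oxiran-2-yl]methanol
Conditions: Ti(OiPr)4 (10 mol %), D-(−)-diethyl tartrate (12 mol %), t-BuOOH, 4 Å MS, CH2Cl2, −20 °C
Reagents that add atoms: tert-butyl hydroperoxide, CC(C)(C)OO
Why: Katsuki–Sharpless asymmetric epoxidation of an (E)-3,3-disubstituted primary allylic alcohol is reagent-controlled, and D-(−)-tartrate should give the (2R,3R)-epoxide (the mirror-image sense of the (2S,3S)-epoxide that geraniol gives with L-(+)-tartrate), which fixes the future C2.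

Step 2
Reactants: 2 [(2R,3R)-3-methyl-3-[(4R,8R)-4,8,12-trimethyltridecyl]oxiran-2-yl]methanol
Product: 3 (2S,3R)-2-(iodomethyl)-3-methyl-3-[(4R,8R)-4,8,12-trimethyltridecyl]oxirane
Conditions: PPh3, I2, imidazole, THF–MeCN, 0 °C
Reagents that add atoms: iodine, II
Why: Appel-type iodination converts the primary hydroxyl into the iodide by SN2 at the CH2 group under imidazole-buffered conditions that should leave the epoxide intact, and no stereocentre is touched.

Step 3
Reactants: 3 (2S,3R)-2-(iodomethyl)-3-methyl-3-[(4R,8R)-4,8,12-trimethyltridecyl]oxirane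
Product: 4 (3R,7R,11R)-3,7,11,15-tetramethylhexadec-1-en-3-ol [(R)-isophytol]
Conditions: Zn dust, EtOH, 70 °C
Reagents that add atoms: none
Why: Zinc inserts into the C–I bond and the β-oxido organozinc fragments (reductive epoxide opening of a 2,3-epoxy iodide) to the transposed tertiary allylic alcohol, and because the C–O bond at the quaternary carbon is never broken its configuration is retained.

Step 4
Reactants: 5 4-{[tert-butyl(dimethyl)silyl]oxy}but-2-yn-1-ol
Product: 7 (2Z)-4-{[tert-butyl(dimethyl)silyl]oxy}-3-iodobut-2-en-1-ol, via cyclic alkenylalanate 6 (not isolated)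
Conditions: NaAlH2(OCH2CH2OMe)2 (Red-Al), THF, 0 °C; then I2, −78 → 0 °C
Reagents that add atoms: iodine, II
Why: Hydroxyl-directed trans-hydroalumination of the propargylic alcohol places aluminium on C3 in a five-membered alanate, and iodinolysis with retention should give the (Z)-3-iodo allylic alcohol (the established Red-Al–iodine sequence).

Step 5
Reactants: 4 (3R,7R,11R)-3,7,11,15-tetramethylhexadec-1-en-3-ol; 7 (2Z)-4-{[tert-butyl(dimethyl)silyl]oxy}-3-iodobut-2-en-1-ol
Product: 9 (2E,6R,10R,14R)-3-({[tert-butyl(dimethyl)silyl]oxy}methyl)-6,10,14,18-tetramethylnonadec-2-ene-1,6-diol, via B-alkyl-9-BBN borane 8 (not isolated)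
Conditions: 9-BBN dimer (excess), THF, 0 °C → rt; then 7, PdCl2(dppf) (5 mol %), AsPh3, Cs2CO3, DMF–H2O, rt
Reagents that add atoms: none
Why: 9-BBN adds to the terminal carbon of the vinyl group and the B-alkyl Suzuki–Miyaura coupling with the alkenyl iodide proceeds with retention of olefin geometry, so the new alkyl branch (future C4) should end up cis to the hydroxymethyl group while the free hydroxyls are tolerated.

Step 6
Reactants: 9 (2E,6R,10R,14R)-3-({[tert-butyl(dimethyl)silyl]oxy}methyl)-6,10,14,18-tetramethylnonadec-2-ene-1,6-diol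
Product: 11 (1R)-1-[(2S,5R)-2-({[tert-butyl(dimethyl)silyl]oxy}methyl)-5-methyl-5-[(4R,8R)-4,8,12-trimethyltridecyl]oxolan-2-yl]ethane-1,2-diol, via epoxy alcohol 10 (not isolated)
Conditions: Ti(OiPr)4, D-(−)-diethyl tartrate, t-BuOOH, 4 Å MS, CH2Cl2, −20 °C; then CSA (10 mol %) on the crude epoxide, CH2Cl2, 0 °C
Reagents that add atoms: tert-butyl hydroperoxide, CC(C)(C)OO
Why: Katsuki–Sharpless epoxidation of the trisubstituted allylic alcohol is reagent-controlled (D-(−)-tartrate, same facial sense as in step 1, giving the (2R,3R)-epoxide 10), and the tertiary hydroxyl should then open the epoxide by acid-catalysed 5-exo attack at its fully substituted carbon with inversion, which closes ring A and sets the future C5 with its two arms already different (CH2OSi and CH(OH)CH2OH).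

Step 7
Reactants: 11 (1R)-1-[(2S,5R)-2-({[tert-butyl(dimethyl)silyl]oxy}methyl)-5-methyl-5-[(4R,8R)-4,8,12-trimethyltridecyl]oxolan-2-yl]ethane-1,2-diol
Product: 12 (2S,5R)-2-({[tert-butyl(dimethyl)silyl]oxy}methyl)-5-methyl-5-[(4R,8R)-4,8,12-trimethyltridecyl]oxolane-2-carbaldehyde
Conditions: NaIO4, THF–H2O, 0 °C → rt
Reagents that add atoms: none
Why: Periodate glycol cleavage (Malaprade reaction) removes the terminal carbon as formaldehyde and leaves a non-enolisable α-alkoxy aldehyde whose quaternary centre cannot epimerise.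

Step 8
Reactants: 12 (2S,5R)-2-({[tert-butyl(dimethyl)silyl]oxy}methyl)-5-methyl-5-[(4R,8R)-4,8,12-trimethyltridecyl]oxolane-2-carbaldehyde
Product: 13 methyl (2S,5R)-2-({[tert-butyl(dimethyl)silyl]oxy}methyl)-5-methyl-5-[(4R,8R)-4,8,12-trimethyltridecyl]oxolane-2-carboxylate
Conditions: NIS, K2CO3, MeOH, rt, dark
Reagents that add atoms: methanol, CO
Why: Oxidative esterification through the hypoiodite of the methanol hemiacetal turns the aldehyde into the methyl ester in one mild step that the primary silyl ether should survive.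

Step 9
Reactants: 13 methyl (2S,5R)-2-({[tert-butyl(dimethyl)silyl]oxy}methyl)-5-methyl-5-[(4R,8R)-4,8,12-trimethyltridecyl]oxolane-2-carboxylate; 14 isopropenylmagnesium bromide (commercial THF solution)
Product: 16 3-[(2S,5R)-2-({[tert-butyl(dimethyl)silyl]oxy}methyl)-5-methyl-5-[(4R,8R)-4,8,12-trimethyltridecyl]oxolan-2-yl]-2,4-dimethylpenta-1,4-dien-3-ol, via isopropenyl ketone 15 (not isolated)
Conditions: 14 (4 equiv), CeCl3 (anhydrous), THF, −78 → 0 °C
Reagents that add atoms: isopropenylmagnesium bromide, C=C(C)[Mg]Br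
Why: Double Grignard addition to the α-alkoxy ester passes through the isopropenyl ketone, CeCl3 favouring 1,2-addition at the hindered enone stage, and the new carbinol carbon bears two identical groups so no stereocentre is formed.

Step 10
Reactants: 16 3-[(2S,5R)-2-({[tert-butyl(dimethyl)silyl]oxy}methyl)-5-methyl-5-[(4R,8R)-4,8,12-trimethyltridecyl]oxolan-2-yl]-2,4-dimethylpenta-1,4-dien-3-ol
Product: 17 3-[(2S,5R)-2-(hydroxymethyl)-5-methyl-5-[(4R,8R)-4,8,12-trimethyltridecyl]oxolan-2-yl]-2,4-dimethylpenta-1,4-dien-3-ol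
Conditions: Bu4NF, THF, 0 °C → rt
Reagents that add atoms: none
Why: Fluoride-driven desilylation frees the primary alcohol without affecting the tertiary bis-allylic alcohol or the olefins.

Step 11
Reactants: 17 3-[(2S,5R)-2-(hydroxymethyl)-5-methyl-5-[(4R,8R)-4,8,12-trimethyltridecyl]oxolan-2-yl]-2,4-dimethylpenta-1,4-dien-3-ol
Product: 18 (2R,5R)-2-(3-hydroxy-2,4-dimethylpenta-1,4-dien-3-yl)-5-methyl-5-[(4R,8R)-4,8,12-trimethyltridecyl]oxolane-2-carbaldehyde
Conditions: Dess–Martin periodinane, NaHCO3, CH2Cl2, 0 °C → rt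
Reagents that add atoms: none
Why: Buffered Dess–Martin oxidation takes the neopentyl primary alcohol to the aldehyde, the tertiary alcohol cannot be oxidised, and bicarbonate guards the bis-allylic carbinol against acid-induced ionisation.

Step 12
Reactants: 18 (2R,5R)-2-(3-hydroxy-2,4-dimethylpenta-1,4-dien-3-yl)-5-methyl-5-[(4R,8R)-4,8,12-trimethyltridecyl]oxolane-2-carbaldehyde; 14 isopropenylmagnesium bromide
Product: 19 3-[(2S,5R)-2-(1-hydroxy-2-methylprop-2-en-1-yl)-5-methyl-5-[(4R,8R)-4,8,12-trimethyltridecyl]oxolan-2-yl]-2,4-dimethylpenta-1,4-dien-3-ol (both epimers at the secondary carbinol)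
Conditions: 14 (3 equiv), THF, −78 °C
Reagents that add atoms: isopropenylmagnesium bromide, C=C(C)[Mg]Br
Why: 1,2-Addition of the Grignard reagent to the aldehyde at low temperature (one equivalent is consumed by the tertiary hydroxyl) should outpace retro-aldol cleavage, and the uncontrolled new carbinol centre is harmless because it becomes the ketone.

Step 13
Reactants: 19 3-[(2S,5R)-2-(1-hydroxy-2-methylprop-2-en-1-yl)-5-methyl-5-[(4R,8R)-4,8,12-trimethyltridecyl]oxolan-2-yl]-2,4-dimethylpenta-1,4-dien-3-ol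
Product: 20 1-[(2R,5R)-2-(3-hydroxy-2,4-dimethylpenta-1,4-dien-3-yl)-5-methyl-5-[(4R,8R)-4,8,12-trimethyltridecyl]oxolan-2-yl]-2-methylprop-2-en-1-one
Conditions: Dess–Martin periodinane, NaHCO3, CH2Cl2, 0 °C → rt
Reagents that add atoms: none
Why: Dess–Martin oxidation of the secondary allylic alcohol gives the 2-methylpropenoyl ketone while the tertiary alcohol is inert, and both epimers converge on one compound.

Step 14
Reactants: 20 1-[(2R,5R)-2-(3-hydroxy-2,4-dimethylpenta-1,4-dien-3-yl)-5-methyl-5-[(4R,8R)-4,8,12-trimethyltridecyl]oxolan-2-yl]-2-methylprop-2-en-1-one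
Product: 21 (2R,5R,9S)-9-hydroxy-2,7,8-trimethyl-9-(prop-1-en-2-yl)-2-[(4R,8R)-4,8,12-trimethyltridecyl]-1-oxaspiro[4.4]non-7-en-6-one
Conditions: (H2IMes)Cl2Ru(=CH-C6H4-2-OiPr) (second-generation Hoveyda–Grubbs catalyst, 10 mol % in two portions), toluene (0.005 M), 100 °C, argon sparge
Reagents that add atoms: none
Why: The ruthenium methylidene formed from the precatalyst exchanges onto one isopropenyl group of the tertiary allylic carbinol (helped by the free hydroxyl), this disubstituted alkylidene adds to the 2-methylpropenoyl olefin by [2+2] cycloaddition, and cycloreversion of the ruthenacyclobutane forms C7=C8 and returns the methylidene while ethylene is swept out. The closest known reaction type is ring-closing metathesis of dienes with two 1,1-disubstituted olefins to tetrasubstituted cyclopentenes and cyclopentenones using N-heterocyclic-carbene ruthenium catalysts at elevated temperature. Ring B closes as a five-membered carbocycle from the hepta-1,6-diene unit (C7, C6, C5, C9, C8 plus the two methylene carbons that are lost), ring A being already in place. C9 becomes stereogenic only here and is controlled by the quaternary C5: in the closing conformer the larger spectator isopropenyl group is expected to sit syn to the small ring oxygen O1 and the hydroxyl syn to the C4 methylene (anti to O1, C–O dipoles opposed), which is the (9S) arrangement of the target. The step needs diastereotopic group selectivity and ring closure in preference to cross-metathesis; the C5 bias, high dilution and the 1,1-disubstitution of every olefin (no homodimerisation) are meant to secure these, and the group selectivity remains an expectation to be checked by NOE on 21.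

Step 15
Reactants: 21 (2R,5R,9S)-9-hydroxy-2,7,8-trimethyl-9-(prop-1-en-2-yl)-2-[(4R,8R)-4,8,12-trimethyltridecyl]-1-oxaspiro[4.4]non-7-en-6-one
Product: 23 (2R,5R,9S)-9-acetyl-9-hydroxy-2,7,8-trimethyl-2-[(4R,8R)-4,8,12-trimethyltridecyl]-1-oxaspiro[4.4]non-7-en-6-one (CNP0373307.2), via ozonide 22 (not isolated)
Conditions: O3, CH2Cl2, −78 °C, Sudan red indicator; then Me2S, −78 °C → rt
Reagents that add atoms: ozone, [O-][O+]=O
Why: Ozone should attack the electron-rich 1,1-disubstituted isopropenyl olefin much faster than the electron-poor, fully substituted enone olefin (as in isopropenyl-selective ozonolysis of enone-containing terpenes), the indicator dye stops the reaction at one equivalent, and reductive work-up of the ozonide gives the methyl ketone without touching any stereocentre.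

**Compound list**

1 | natural (2E,7R,11R)-phytol | OC/C=C(\C)CCC[C@H](C)CCC[C@H](C)CCCC(C)C | starting material
2 | [(2R,3R)-3-methyl-3-[(4R,8R)-4,8,12-trimethyltridecyl]oxiran-2-yl]methanol | OC[C@H]1O[C@]1(C)CCC[C@H](C)CCC[C@H](C)CCCC(C)C | intermediate
3 | (2S,3R)-2-(iodomethyl)-3-methyl-3-[(4R,8R)-4,8,12-trimethyltridecyl]oxirane | IC[C@H]1O[C@]1(C)CCC[C@H](C)CCC[C@H](C)CCCC(C)C | intermediate
4 | (3R,7R,11R)-3,7,11,15-tetramethylhexadec-1-en-3-ol | C=C[C@@](C)(CCC[C@H](C)CCC[C@H](C)CCCC(C)C)O | intermediate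
5 | 4-{[tert-butyl(dimethyl)silyl]oxy}but-2-yn-1-ol | OCC#CCO[Si](C)(C)C(C)(C)C | starting material
6 | sodium cyclic alkenylalanate (five-membered O–Al–C ring, two 2-methoxyethoxy groups on Al, CH2OSi on the Al-bound alkene carbon) | [Na+].COCCO[Al-]1(OCCOC)OCC=C1CO[Si](C)(C)C(C)(C)C | intermediate
7 | (2Z)-4-{[tert-butyl(dimethyl)silyl]oxy}-3-iodobut-2-en-1-ol | OC/C=C(\I)CO[Si](C)(C)C(C)(C)C | intermediate
8 | 9-[(3S,7R,11R)-3-hydroxy-3,7,11,15-tetramethylhexadecyl]-9-borabicyclo[3.3.1]nonane | B1(CC[C@@](C)(CCC[C@H](C)CCC[C@H](C)CCCC(C)C)O)C2CCCC1CCC2 | intermediate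
9 | (2E,6R,10R,14R)-3-({[tert-butyl(dimethyl)silyl]oxy}methyl)-6,10,14,18-tetramethylnonadec-2-ene-1,6-diol | OC/C=C(\CC[C@@](C)(CCC[C@H](C)CCC[C@H](C)CCCC(C)C)O)CO[Si](C)(C)C(C)(C)C | intermediate
10 | [(2R,3R)-3-({[tert-butyl(dimethyl)silyl]oxy}methyl)-3-[(3R,7R,11R)-3-hydroxy-3,7,11,15-tetramethylhexadecyl]oxiran-2-yl]methanol | OC[C@H]1O[C@]1(CC[C@@](C)(CCC[C@H](C)CCC[C@H](C)CCCC(C)C)O)CO[Si](C)(C)C(C)(C)C | intermediate
11 | (1R)-1-[(2S,5R)-2-({[tert-butyl(dimethyl)silyl]oxy}methyl)-5-methyl-5-[(4R,8R)-4,8,12-trimethyltridecyl]oxolan-2-yl]ethane-1,2-diol | OC[C@@H](O)[C@@]1(CO[Si](C)(C)C(C)(C)C)CC[C@@](C)(CCC[C@H](C)CCC[C@H](C)CCCC(C)C)O1 | intermediate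
12 | (2S,5R)-2-({[tert-butyl(dimethyl)silyl]oxy}methyl)-5-methyl-5-[(4R,8R)-4,8,12-trimethyltridecyl]oxolane-2-carbaldehyde | O=C[C@@]1(CO[Si](C)(C)C(C)(C)C)CC[C@@](C)(CCC[C@H](C)CCC[C@H](C)CCCC(C)C)O1 | intermediate
13 | methyl (2S,5R)-2-({[tert-butyl(dimethyl)silyl]oxy}methyl)-5-methyl-5-[(4R,8R)-4,8,12-trimethyltridecyl]oxolane-2-carboxylate | COC(=O)[C@@]1(CO[Si](C)(C)C(C)(C)C)CC[C@@](C)(CCC[C@H](C)CCC[C@H](C)CCCC(C)C)O1 | intermediate
14 | isopropenylmagnesium bromide | C=C(C)[Mg]Br | starting material
15 | 1-[(2S,5R)-2-({[tert-butyl(dimethyl)silyl]oxy}methyl)-5-methyl-5-[(4R,8R)-4,8,12-trimethyltridecyl]oxolan-2-yl]-2-methylprop-2-en-1-one | C=C(C)C(=O)[C@@]1(CO[Si](C)(C)C(C)(C)C)CC[C@@](C)(CCC[C@H](C)CCC[C@H](C)CCCC(C)C)O1 | intermediate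
16 | 3-[(2S,5R)-2-({[tert-butyl(dimethyl)silyl]oxy}methyl)-5-methyl-5-[(4R,8R)-4,8,12-trimethyltridecyl]oxolan-2-yl]-2,4-dimethylpenta-1,4-dien-3-ol | C=C(C)C(O)(C(C)=C)[C@@]1(CO[Si](C)(C)C(C)(C)C)CC[C@@](C)(CCC[C@H](C)CCC[C@H](C)CCCC(C)C)O1 | intermediate
17 | 3-[(2S,5R)-2-(hydroxymethyl)-5-methyl-5-[(4R,8R)-4,8,12-trimethyltridecyl]oxolan-2-yl]-2,4-dimethylpenta-1,4-dien-3-ol | C=C(C)C(O)(C(C)=C)[C@@]1(CO)CC[C@@](C)(CCC[C@H](C)CCC[C@H](C)CCCC(C)C)O1 | intermediate
18 | (2R,5R)-2-(3-hydroxy-2,4-dimethylpenta-1,4-dien-3-yl)-5-methyl-5-[(4R,8R)-4,8,12-trimethyltridecyl]oxolane-2-carbaldehyde | C=C(C)C(O)(C(C)=C)[C@@]1(C=O)CC[C@@](C)(CCC[C@H](C)CCC[C@H](C)CCCC(C)C)O1 | intermediate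
19 | 3-[(2S,5R)-2-(1-hydroxy-2-methylprop-2-en-1-yl)-5-methyl-5-[(4R,8R)-4,8,12-trimethyltridecyl]oxolan-2-yl]-2,4-dimethylpenta-1,4-dien-3-ol (epimers at the secondary carbinol) | C=C(C)C(O)(C(C)=C)[C@@]1(C(O)C(C)=C)CC[C@@](C)(CCC[C@H](C)CCC[C@H](C)CCCC(C)C)O1 | intermediate
20 | 1-[(2R,5R)-2-(3-hydroxy-2,4-dimethylpenta-1,4-dien-3-yl)-5-methyl-5-[(4R,8R)-4,8,12-trimethyltridecyl]oxolan-2-yl]-2-methylprop-2-en-1-one | C=C(C)C(=O)[C@]1(C(O)(C(C)=C)C(C)=C)CC[C@@](C)(CCC[C@H](C)CCC[C@H](C)CCCC(C)C)O1 | intermediate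
21 | (2R,5R,9S)-9-hydroxy-2,7,8-trimethyl-9-(prop-1-en-2-yl)-2-[(4R,8R)-4,8,12-trimethyltridecyl]-1-oxaspiro[4.4]non-7-en-6-one | C=C(C)[C@]1(O)C(C)=C(C)C(=O)[C@@]12CC[C@@](C)(CCC[C@H](C)CCC[C@H](C)CCCC(C)C)O2 | intermediate
22 | secondary ozonide of 21 (3-methyl-1,2,4-trioxolan-3-yl group on C9 in place of the isopropenyl group) | CC1(OCOO1)[C@]2(O)C(C)=C(C)C(=O)[C@@]23CC[C@@](C)(CCC[C@H](C)CCC[C@H](C)CCCC(C)C)O3 | intermediate
23 | (2R,5R,9S)-9-acetyl-9-hydroxy-2,7,8-trimethyl-2-[(4R,8R)-4,8,12-trimethyltridecyl]-1-oxaspiro[4.4]non-7-en-6-one | CC(=O)[C@]1(O)C(C)=C(C)C(=O)[C@@]12CC[C@@](C)(CCC[C@H](C)CCC[C@H](C)CCCC(C)C)O2 | target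

**Step count and risks**

Total step count: 15. Longest linear sequence: 14 steps (1 to 23 through steps 1–3 and 5–15); step 4 is a one-step branch.

Steps most likely to fail:

Step 14. The closure may stall because the disubstituted ruthenium alkylidene has to add to an electron-poor, 1,1-disubstituted enone olefin beside a quaternary carbon, so catalyst decomposition can outrun turnover. The choice between the two isopropenyl groups may also erode at the temperature needed. The fallback sets out from 19 and closes the ring at the allylic-alcohol oxidation level, where both reacting olefins are electron-rich. Metathesis of 19 (carbinol epimers separated first if they behave differently) with (H2IMes)Cl2Ru(=CH-C6H4-2-OiPr), or with its 1,3-bis(2-methylphenyl)imidazolidin-2-ylidene analogue made for tetrasubstituted olefins, in toluene at 60–80 °C should give the spiro diol (2R,5S,9S)-2,7,8-trimethyl-9-(prop-1-en-2-yl)-2-[(4R,8R)-4,8,12-trimethyltridecyl]-1-oxaspiro[4.4]non-7-ene-6,9-diol F1. Oxidation of its secondary allylic hydroxyl with MnO2 or Dess–Martin periodinane then comes back to the route at 21.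

Step 9. The second addition may stop at the hindered isopropenyl ketone or divert into conjugate addition at its exposed methylene terminus. The fallback sets out from 12 and builds the carbinol one carbonyl addition at a time. Addition of 14 to aldehyde 12 at −78 °C should give the allylic alcohol 1-[(2S,5R)-2-({[tert-butyl(dimethyl)silyl]oxy}methyl)-5-methyl-5-[(4R,8R)-4,8,12-trimethyltridecyl]oxolan-2-yl]-2-methylprop-2-en-1-ol F2. Dess–Martin oxidation gives ketone 15, now isolated and purified. The organocerium reagent from 2-bromopropene, t-BuLi and CeCl3 is then added at −78 °C, where 1,2-addition is the rule, and the route is rejoined at 16.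

Step 15. Ozone may go on to attack the tetrasubstituted enone olefin once the isopropenyl group is consumed, or the hydroxy ketone may suffer oxidative cleavage during work-up. The fallback sets out from 21 and uses dihydroxylation with catalytic OsO4 and N-methylmorpholine N-oxide in acetone–water, which should leave the hindered, electron-poor enone olefin alone. This gives the triol (2R,5R,9R)-9-(1,2-dihydroxypropan-2-yl)-9-hydroxy-2,7,8-trimethyl-2-[(4R,8R)-4,8,12-trimethyltridecyl]-1-oxaspiro[4.4]non-7-en-6-one F3. One equivalent of NaIO4 at 0 °C is expected to cleave the primary–tertiary glycol faster than the crowded ditertiary one and so comes back to the route at 23.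

**Further compounds**

F1 | step 14 | (2R,5S,9S)-2,7,8-trimethyl-9-(prop-1-en-2-yl)-2-[(4R,8R)-4,8,12-trimethyltridecyl]-1-oxaspiro[4.4]non-7-ene-6,9-diol (epimers at C6) | C=C(C)[C@]1(O)C(C)=C(C)C(O)[C@@]12CC[C@@](C)(CCC[C@H](C)CCC[C@H](C)CCCC(C)C)O2
F2 | step 9 | 1-[(2S,5R)-2-({[tert-butyl(dimethyl)silyl]oxy}methyl)-5-methyl-5-[(4R,8R)-4,8,12-trimethyltridecyl]oxolan-2-yl]-2-methylprop-2-en-1-ol (carbinol epimers) | C=C(C)C(O)[C@@]1(CO[Si](C)(C)C(C)(C)C)CC[C@@](C)(CCC[C@H](C)CCC[C@H](C)CCCC(C)C)O1
F3 | step 15 | (2R,5R,9R)-9-(1,2-dihydroxypropan-2-yl)-9-hydroxy-2,7,8-trimethyl-2-[(4R,8R)-4,8,12-trimethyltridecyl]-1-oxaspiro[4.4]non-7-en-6-one (epimers at the side-chain carbinol) | CC(O)(CO)[C@]1(O)C(C)=C(C)C(=O)[C@@]12CC[C@@](C)(CCC[C@H](C)CCC[C@H](C)CCCC(C)C)O2
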